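**Retrosynthetic overview**

1. Locants are germacrane-type: C6 = lactone O–CH, C7 = ring-fusion CH, C8 = CH–O-acyl, C9 = CH–OH, C1=C10 (Z) and C4=C5 (E) = ring alkenes, C11/C12/C13 = lactone α-carbon, carbonyl and exocyclic CH2. Last disconnections: the C9 silyl ether, then the C8 ester (alcohol 22 + epoxy acid 26).
2. Key disconnection: the α-methylene-γ-butyrolactone (ring O–C6–C7–C11–C12) is cut at C7–C11, O6–C12 and C11=C13 into three components: macrocyclic epoxy alcohol 17, Ph3P=C=C=O (18) and formaldehyde (19).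
3. Enabling feature: C7 of the five-membered lactone ring lies between two oxygen-bearing ring carbons (C6–O of the lactone, C8–O of the ester), and the C7–C11 and C8–O bonds are anti. A threo 6-hydroxy-7,8-cis-epoxide therefore lets an O6-tethered C11 nucleophile open the oxirane at C7 with inversion and frees O8 as the only hydroxyl.
4. Ten-membered carbocycle: ring-closing metathesis at the Z-trisubstituted C1=C10 alkene of diene 16; the C2–C3 bond comes from an allyl–allyl coupling.
5. Open chain: acetylene is the C7–C8 linchpin between enals 5 and 4 (two catalyst-controlled alkynylations), followed by Lindlar reduction and hydroxyl-directed epoxidation. Ring order: oxirane, ten-membered carbocycle, γ-lactone; the second oxirane arrives with acid 26.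

Key step: step 13

Assumption: the (R,R)-ProPhenol/zinc catalyst is taken to deliver alkynylzinc reagents to the Re face of an aldehyde and the (S,S)-catalyst to the Si face; if the opposite sense applies, the ligands of steps 3 and 6 are exchanged.

**Route**

Step 1
Reactants: 1 2,2-dimethoxyacetaldehyde (60% in water); 2 ethyl 2-(triphenyl-λ5-phosphanylidene)propanoate
Product: 3 ethyl (2E)-4,4-dimethoxy-2-methylbut-2-enoate
Conditions: CH2Cl2, rt
Reagents that add atoms: none
Why: Wittig olefination with the α-methyl-substituted stabilised ylide should give the (E)-trisubstituted enoate (the future C3–C4=C5–C6 array), the acetal keeping the second carbonyl latent.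

Step 2
Reactants: 3 ethyl (2E)-4,4-dimethoxy-2-methylbut-2-enoate
Product: 4 ethyl (2E)-2-methyl-4-oxobut-2-enoate
Conditions: 1 M HCl (aq), THF, 0 °C to rt
Reagents that add atoms: water, O
Why: Acid-catalysed acetal hydrolysis should release the aldehyde (future C6) while the conjugated E-alkene and the ester stay unchanged.

Step 3
Reactants: 5 methacrolein (2-methylprop-2-enal); 6 ethynyltrimethylsilane
Product: 7 (3R)-4-methyl-1-(trimethylsilyl)pent-4-en-1-yn-3-ol
Conditions: Me2Zn (3 equiv), (S,S)-ProPhenol (20 mol%), Ph3P=O (40 mol%), toluene, 4 °C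
Reagents that add atoms: none
Why: Catalytic asymmetric alkynylation (zinc acetylide addition under the dinuclear zinc–ProPhenol catalyst) should deliver the acetylide to the Si face of the enal in the usual 1,2-sense and so set the (R)-carbinol that becomes C9.

Step 4
Reactants: 7 (3R)-4-methyl-1-(trimethylsilyl)pent-4-en-1-yn-3-ol
Product: 8 (3R)-3-[(tert-butyldimethylsilyl)oxy]-4-methyl-1-(trimethylsilyl)pent-4-en-1-yne
Conditions: TBSCl, imidazole, DMF, rt
Reagents that add atoms: tert-butyldimethylsilyl chloride, CC(C)(C)[Si](C)(C)Cl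
Why: Silyl ether formation protects the C9 oxygen, which must stay masked to the last step so that only the C8 oxygen is acylated later.

Step 5
Reactants: 8 (3R)-3-[(tert-butyldimethylsilyl)oxy]-4-methyl-1-(trimethylsilyl)pent-4-en-1-yne
Product: 9 (3R)-3-[(tert-butyldimethylsilyl)oxy]-4-methylpent-4-en-1-yne
Conditions: K2CO3 (0.2 equiv), MeOH, rt
Reagents that add atoms: none
Why: Base-mediated protodesilylation of the alkynylsilane should free the terminal alkyne without touching the silyl ether or the stereocentre.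

Step 6
Reactants: 9 (3R)-3-[(tert-butyldimethylsilyl)oxy]-4-methylpent-4-en-1-yne; 4 ethyl (2E)-2-methyl-4-oxobut-2-enoate
Product: 10 ethyl (2E,4S,7R)-7-[(tert-butyldimethylsilyl)oxy]-4-hydroxy-2,8-dimethylnona-2,8-dien-5-ynoate
Conditions: Me2Zn (3 equiv), (R,R)-ProPhenol (20 mol%), Ph3P=O (40 mol%), toluene, 4 °C
Reagents that add atoms: none
Why: A second ProPhenol/zinc-catalysed asymmetric alkynylation with the antipodal ligand should add the acetylide of 9 to the Re face of the aldehyde of 4 and set the (4S)-carbinol (future C6) under catalyst control, the existing silyloxy centre being too remote across the alkyne to interfere.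

Step 7
Reactants: 10 ethyl (2E,4S,7R)-7-[(tert-butyldimethylsilyl)oxy]-4-hydroxy-2,8-dimethylnona-2,8-dien-5-ynoate
Product: 11 ethyl (2E,4R,5Z,7S)-7-[(tert-butyldimethylsilyl)oxy]-4-hydroxy-2,8-dimethylnona-2,5,8-trienoate (same spatial arrangement as 10; the descriptors change by priority only)
Conditions: H2 (1 atm), Pd/CaCO3 poisoned with Pb(OAc)2 (Lindlar catalyst), quinoline, EtOAc, rt
Reagents that add atoms: none
Why: Lindlar semihydrogenation (syn addition of H2) should give the Z-alkene C7=C8, the enoate and the 1,1-disubstituted alkene being reduced far more slowly than the alkyne.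

Step 8
Reactants: 11 ethyl (2E,4R,5Z,7S)-7-[(tert-butyldimethylsilyl)oxy]-4-hydroxy-2,8-dimethylnona-2,5,8-trienoate
Product: 12 ethyl (2E,4S)-4-[(2R,3R)-3-{(1R)-1-[(tert-butyldimethylsilyl)oxy]-2-methylprop-2-en-1-yl}oxiran-2-yl]-4-hydroxy-2-methylbut-2-enoate (cis-oxirane, threo to both flanking oxygens)
Conditions: VO(acac)2 (5 mol%), t-BuOOH (decane), CH2Cl2, 0 °C to rt
Reagents that add atoms: tert-butyl hydroperoxide, CC(C)(C)OO
Why: Hydroxyl-directed epoxidation (peroxide delivery from a vanadium alkoxide) should oxidise only the Z-alkene allylic to the free C6 hydroxyl and, because allylic 1,3-strain holds H6 in the alkene plane, should place the oxirane syn to that hydroxyl on the face that also carries the C9 silyloxy group, while the electron-poor enoate alkene and the isopropenyl group (no free allylic hydroxyl) are not addressed.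

Step 9
Reactants: 12 ethyl (2E,4S)-4-[(2R,3R)-3-{(1R)-1-[(tert-butyldimethylsilyl)oxy]-2-methylprop-2-en-1-yl}oxiran-2-yl]-4-hydroxy-2-methylbut-2-enoate
Product: 13 (2E,4S)-4-[(2R,3R)-3-{(1R)-1-[(tert-butyldimethylsilyl)oxy]-2-methylprop-2-en-1-yl}oxiran-2-yl]-2-methylbut-2-ene-1,4-diol
Conditions: i-Bu2AlH (3.5 equiv), CH2Cl2, −78 °C; aqueous Rochelle salt
Reagents that add atoms: none
Why: Low-temperature DIBAL-H reduction should take the enoate to the primary allylic alcohol by 1,2-hydride delivery without opening the hindered oxirane.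

Step 10
Reactants: 13 (2E,4S)-4-[(2R,3R)-3-{(1R)-1-[(tert-butyldimethylsilyl)oxy]-2-methylprop-2-en-1-yl}oxiran-2-yl]-2-methylbut-2-ene-1,4-diol
Product: 14 (1S,2E)-4-bromo-1-[(2R,3R)-3-{(1R)-1-[(tert-butyldimethylsilyl)oxy]-2-methylprop-2-en-1-yl}oxiran-2-yl]-3-methylbut-2-en-1-ol
Conditions: CBr4 (1.05 equiv), PPh3, CH2Cl2, −30 to 0 °C
Reagents that add atoms: carbon tetrabromide, BrC(Br)(Br)Br
Why: The Appel reaction should convert only the unhindered primary allylic alcohol into the bromide (SN2 at carbon), the secondary C6 hydroxyl being shielded by the oxirane and the trisubstituted alkene.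

Step 11
Reactants: 14 (1S,2E)-4-bromo-1-[(2R,3R)-3-{(1R)-1-[(tert-butyldimethylsilyl)oxy]-2-methylprop-2-en-1-yl}oxiran-2-yl]-3-methylbut-2-en-1-ol; 15 allyltributylstannane
Product: 16 (1S,2E)-1-[(2R,3R)-3-{(1R)-1-[(tert-butyldimethylsilyl)oxy]-2-methylprop-2-en-1-yl}oxiran-2-yl]-3-methylhepta-2,6-dien-1-ol
Conditions: Pd(PPh3)4 (5 mol%), THF, 50 °C
Reagents that add atoms: none
Why: Allyl–allyl cross-coupling of Stille type (oxidative addition of zerovalent palladium to the allylic bromide, transmetalation from tin, reductive elimination at the primary terminus) should form the C2–C3 bond with retention of the E-alkene under neutral conditions that spare the epoxy alcohol.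

Step 12
Reactants: 16 (1S,2E)-1-[(2R,3R)-3-{(1R)-1-[(tert-butyldimethylsilyl)oxy]-2-methylprop-2-en-1-yl}oxiran-2-yl]-3-methylhepta-2,6-dien-1-ol
Product: 17 (1R,2S,3E,7Z,9R,10R)-9-[(tert-butyldimethylsilyl)oxy]-4,8-dimethyl-11-oxabicyclo[8.1.0]undeca-3,7-dien-2-ol
Conditions: second-generation Hoveyda–Grubbs catalyst (10 mol%), 1,4-benzoquinone (20 mol%), toluene (1 mM), 80 °C
Reagents that add atoms: none
Why: Ring-closing metathesis between the terminal vinyl and the isopropenyl group should close the ten-membered carbocycle with loss of ethylene, the medium ring enforcing the Z geometry of the new trisubstituted C1=C10 alkene while the E-trisubstituted C4=C5 alkene is inert to the catalyst.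

Step 13
Reactants: 17 (1R,2S,3E,7Z,9R,10R)-9-[(tert-butyldimethylsilyl)oxy]-4,8-dimethyl-11-oxabicyclo[8.1.0]undeca-3,7-dien-2-ol; 18 (triphenylphosphoranylidene)ketene; 19 formaldehyde (charged as paraformaldehyde)
Product: 22 (3aR,4R,5R,6Z,10E,11aS)-5-[(tert-butyldimethylsilyl)oxy]-4-hydroxy-6,10-dimethyl-3-methylidene-3a,4,5,8,9,11a-hexahydrocyclodeca[b]furan-2(3H)-one, via ester ylide 20 (not isolated), via lactone ylide 21 (not isolated)
Conditions: 18 (1.3 equiv), toluene, 60 °C; LiClO4 (2 equiv), THF, 70 °C; then paraformaldehyde, 60 °C; one pot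
Reagents that add atoms: none
Why: Proposed new method: the C6 hydroxyl of 17 adds across the C=C bond of 18 to give the ester-stabilised ylide 20, whose ylide carbon (future C11), tethered through O6 and the future C12 carbonyl, opens the LiClO4-activated oxirane at C7 by backside attack; proton transfer from the resulting α-acyl phosphonium to the C8 alkoxide gives the hydroxy lactone ylide 21, which undergoes Wittig olefination with formaldehyde to install the C11=C13 methylene. The closest known reaction types are the three-component alcohol/ketenylidenephosphorane/aldehyde ester synthesis, the oxirane opening by phosphorus-stabilised carbanions that starts the Wadsworth–Emmons cyclopropanation, and the methylenation of α-phosphoranylidene lactones with formaldehyde. The γ-lactone ring (O–C6–C7–C11–C12) closes in the 5-exo-tet mode, and the 6-endo alternative at C8 is disfavoured because the two-atom ester tether cannot reach the backside of the C8–O bond. C7 is the only centre that changes: it is inverted by the stereospecific SN2 opening, which the threo relation of O6 to the cis-oxirane makes geometrically possible, so that C11 ends cis to O6 (cis ring fusion) and anti to the oxygen that stays on C8 with retention. The step needs C-alkylation to win over cyclopropane formation (through an oxaphospholane) and over translactonisation: the acidic α-hydrogen of the phosphonium intermediate is transferred to the alkoxide, leaving a neutral ylide whose carbonyl is too electron-rich to be attacked, and the C8 hydroxyl emerges as the only free hydroxyl, ready for the next acylation.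

Step 14
Reactants: 23 methyl angelate, methyl (2Z)-2-methylbut-2-enoate
Product: 24 (2Z)-2-methylbut-2-en-1-ol
Conditions: i-Bu2AlH (2.2 equiv), CH2Cl2, −78 to 0 °C
Reagents that add atoms: none
Why: DIBAL-H reduction of the ester at low temperature should give the allylic alcohol with the Z (angelate) geometry intact.

Step 15
Reactants: 24 (2Z)-2-methylbut-2-en-1-ol
Product: 25 [(2R,3S)-2,3-dimethyloxiran-2-yl]methanol
Conditions: Ti(Oi-Pr)4 (10 mol%), D-(−)-diethyl tartrate (12 mol%), t-BuOOH, 4 Å molecular sieves, CH2Cl2, −20 °C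
Reagents that add atoms: tert-butyl hydroperoxide, CC(C)(C)OO
Why: Sharpless asymmetric epoxidation with D-(−)-diethyl tartrate should deliver oxygen to the face of the Z-allylic alcohol that gives the (2R,3S)-epoxy alcohol, both oxirane centres being set together and the cis relation of CH2OH and the C3 methyl following from the alkene geometry.

Step 16
Reactants: 25 [(2R,3S)-2,3-dimethyloxiran-2-yl]methanol
Product: 26 (2S,3S)-2,3-dimethyloxirane-2-carboxylic acid
Conditions: RuCl3·xH2O (2 mol%), NaIO4 (4 equiv), CCl4/MeCN/H2O, rt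
Reagents that add atoms: water, O; sodium periodate (terminal oxidant, oxygen source of RuO4), [Na+].[O-]I(=O)(=O)=O
Why: Ruthenium tetroxide oxidation should take the primary alcohol to the acid, the fully substituted α-carbon being unable to epimerise (its descriptor changes from R to S by priority only).

Step 17
Reactants: 22 (3aR,4R,5R,6Z,10E,11aS)-5-[(tert-butyldimethylsilyl)oxy]-4-hydroxy-6,10-dimethyl-3-methylidene-3a,4,5,8,9,11a-hexahydrocyclodeca[b]furan-2(3H)-one; 26 (2S,3S)-2,3-dimethyloxirane-2-carboxylic acid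
Product: 27 (3aS,4R,5R,6Z,10E,11aS)-5-[(tert-butyldimethylsilyl)oxy]-6,10-dimethyl-3-methylidene-2-oxo-2,3,3a,4,5,8,9,11a-octahydrocyclodeca[b]furan-4-yl (2S,3S)-2,3-dimethyloxirane-2-carboxylate
Conditions: 2-methyl-6-nitrobenzoic anhydride, DMAP, Et3N, CH2Cl2, rt
Reagents that add atoms: none
Why: Shiina esterification (mixed-anhydride activation with nucleophilic catalysis by DMAP) should acylate the C8 hydroxyl, the only free hydroxyl of 22, with the hindered acid without touching a stereocentre.

Step 18
Reactants: 27 (3aS,4R,5R,6Z,10E,11aS)-5-[(tert-butyldimethylsilyl)oxy]-6,10-dimethyl-3-methylidene-2-oxo-2,3,3a,4,5,8,9,11a-octahydrocyclodeca[b]furan-4-yl (2S,3S)-2,3-dimethyloxirane-2-carboxylate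
Product: 28 (3aS,4R,5R,6Z,10E,11aS)-5-hydroxy-6,10-dimethyl-3-methylidene-2-oxo-2,3,3a,4,5,8,9,11a-octahydrocyclodeca[b]furan-4-yl (2S,3S)-2,3-dimethyloxirane-2-carboxylate (CNP0318223.3)
Conditions: HF·pyridine, pyridine, THF, 0 °C to rt
Reagents that add atoms: none
Why: Fluoride-induced cleavage of the silyl ether with pyridine-buffered HF·pyridine should free the C9 hydroxyl under conditions too mild for acyl migration, oxirane opening or transannular cyclisation, giving the target.

**Compound list**

1 | 2,2-dimethoxyacetaldehyde | COC(OC)C=O | starting material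
2 | ethyl 2-(triphenyl-λ5-phosphanylidene)propanoate | CCOC(=O)C(C)=P(c1ccccc1)(c1ccccc1)c1ccccc1 | starting material
3 | ethyl (2E)-4,4-dimethoxy-2-methylbut-2-enoate | CCOC(=O)/C(C)=C/C(OC)OC | intermediate
4 | ethyl (2E)-2-methyl-4-oxobut-2-enoate | CCOC(=O)/C(C)=C/C=O | intermediate
5 | methacrolein (2-methylprop-2-enal) | CC(=C)C=O | starting material
6 | ethynyltrimethylsilane | C#C[Si](C)(C)C | starting material
7 | (3R)-4-methyl-1-(trimethylsilyl)pent-4-en-1-yn-3-ol | C[Si](C)(C)C#C[C@H](O)C(C)=C | intermediate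
8 | (3R)-3-[(tert-butyldimethylsilyl)oxy]-4-methyl-1-(trimethylsilyl)pent-4-en-1-yne | C[Si](C)(C)C#C[C@H](O[Si](C)(C)C(C)(C)C)C(C)=C | intermediate
9 | (3R)-3-[(tert-butyldimethylsilyl)oxy]-4-methylpent-4-en-1-yne | C#C[C@H](O[Si](C)(C)C(C)(C)C)C(C)=C | intermediate
10 | ethyl (2E,4S,7R)-7-[(tert-butyldimethylsilyl)oxy]-4-hydroxy-2,8-dimethylnona-2,8-dien-5-ynoate | CCOC(=O)/C(C)=C/[C@H](O)C#C[C@H](O[Si](C)(C)C(C)(C)C)C(C)=C | intermediate
11 | ethyl (2E,4R,5Z,7S)-7-[(tert-butyldimethylsilyl)oxy]-4-hydroxy-2,8-dimethylnona-2,5,8-trienoate | CCOC(=O)/C(C)=C/[C@H](O)/C=C\[C@H](O[Si](C)(C)C(C)(C)C)C(C)=C | intermediate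
12 | ethyl (2E,4S)-4-[(2R,3R)-3-{(1R)-1-[(tert-butyldimethylsilyl)oxy]-2-methylprop-2-en-1-yl}oxiran-2-yl]-4-hydroxy-2-methylbut-2-enoate | CCOC(=O)/C(C)=C/[C@H](O)[C@H]1O[C@H]1[C@H](O[Si](C)(C)C(C)(C)C)C(C)=C | intermediate
13 | (2E,4S)-4-[(2R,3R)-3-{(1R)-1-[(tert-butyldimethylsilyl)oxy]-2-methylprop-2-en-1-yl}oxiran-2-yl]-2-methylbut-2-ene-1,4-diol | OC/C(C)=C/[C@H](O)[C@H]1O[C@H]1[C@H](O[Si](C)(C)C(C)(C)C)C(C)=C | intermediate
14 | (1S,2E)-4-bromo-1-[(2R,3R)-3-{(1R)-1-[(tert-butyldimethylsilyl)oxy]-2-methylprop-2-en-1-yl}oxiran-2-yl]-3-methylbut-2-en-1-ol | BrC/C(C)=C/[C@H](O)[C@H]1O[C@H]1[C@H](O[Si](C)(C)C(C)(C)C)C(C)=C | intermediate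
15 | allyltributylstannane | C=CC[Sn](CCCC)(CCCC)CCCC | starting material
16 | (1S,2E)-1-[(2R,3R)-3-{(1R)-1-[(tert-butyldimethylsilyl)oxy]-2-methylprop-2-en-1-yl}oxiran-2-yl]-3-methylhepta-2,6-dien-1-ol | C=CCC/C(C)=C/[C@H](O)[C@H]1O[C@H]1[C@H](O[Si](C)(C)C(C)(C)C)C(C)=C | intermediate
17 | (1R,2S,3E,7Z,9R,10R)-9-[(tert-butyldimethylsilyl)oxy]-4,8-dimethyl-11-oxabicyclo[8.1.0]undeca-3,7-dien-2-ol | O[C@H]1/C=C(\C)CC/C=C(/C)[C@@H](O[Si](C)(C)C(C)(C)C)[C@@H]2O[C@H]12 | intermediate
18 | (triphenylphosphoranylidene)ketene | O=C=C=P(c1ccccc1)(c1ccccc1)c1ccccc1 | starting material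
19 | formaldehyde (as paraformaldehyde) | C=O | starting material
20 | ester ylide: (triphenyl-λ5-phosphanylidene)acetate of alcohol 17 at its hydroxyl (stereocentres as in 17) | O=C(C=P(c1ccccc1)(c1ccccc1)c1ccccc1)O[C@H]1/C=C(\C)CC/C=C(/C)[C@@H](O[Si](C)(C)C(C)(C)C)[C@@H]2O[C@H]12 | intermediate
21 | lactone ylide: lactone 22 with the exocyclic CH2 replaced by PPh3 (3-(triphenyl-λ5-phosphanylidene) lactone, stereocentres as in 22) | c1ccccc1P(c1ccccc1)(c1ccccc1)=C1C(=O)O[C@H]2/C=C(\C)CC/C=C(/C)[C@@H](O[Si](C)(C)C(C)(C)C)[C@H](O)[C@@H]12 | intermediate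
22 | (3aR,4R,5R,6Z,10E,11aS)-5-[(tert-butyldimethylsilyl)oxy]-4-hydroxy-6,10-dimethyl-3-methylidene-3a,4,5,8,9,11a-hexahydrocyclodeca[b]furan-2(3H)-one | C=C1C(=O)O[C@H]2/C=C(\C)CC/C=C(/C)[C@@H](O[Si](C)(C)C(C)(C)C)[C@H](O)[C@@H]12 | intermediate
23 | methyl angelate, methyl (2Z)-2-methylbut-2-enoate | C/C=C(/C)C(=O)OC | starting material
24 | (2Z)-2-methylbut-2-en-1-ol | C/C=C(/C)CO | intermediate
25 | [(2R,3S)-2,3-dimethyloxiran-2-yl]methanol | OC[C@@]1(C)O[C@H]1C | intermediate
26 | (2S,3S)-2,3-dimethyloxirane-2-carboxylic acid | OC(=O)[C@@]1(C)O[C@H]1C | intermediate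
27 | (3aS,4R,5R,6Z,10E,11aS)-5-[(tert-butyldimethylsilyl)oxy]-6,10-dimethyl-3-methylidene-2-oxo-2,3,3a,4,5,8,9,11a-octahydrocyclodeca[b]furan-4-yl (2S,3S)-2,3-dimethyloxirane-2-carboxylate | C=C1C(=O)O[C@H]2/C=C(\C)CC/C=C(/C)[C@@H](O[Si](C)(C)C(C)(C)C)[C@H](OC(=O)[C@@]3(C)O[C@H]3C)[C@@H]12 | intermediate
28 | (3aS,4R,5R,6Z,10E,11aS)-5-hydroxy-6,10-dimethyl-3-methylidene-2-oxo-2,3,3a,4,5,8,9,11a-octahydrocyclodeca[b]furan-4-yl (2S,3S)-2,3-dimethyloxirane-2-carboxylate | C=C1C(=O)O[C@H]2/C=C(\C)CC/C=C(/C)[C@@H](O)[C@H](OC(=O)[C@@]3(C)O[C@H]3C)[C@@H]12 | target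

**Step count and risks**

Total step count: 18. Longest linear sequence: 13 steps (steps 3 to 13, then 17 and 18); steps 1–2 (aldehyde 4) and 14–16 (acid 26) are side branches.

Steps most likely to fail:

1. Step 13 (Proposed new method). The neutral ester ylide may be too weak a nucleophile for the 1,2-disubstituted oxirane, or the hydroxy phosphonium intermediate may collapse through an oxaphospholane to a cyclopropane. Fallback, setting out from 17: Steglich esterification with (diethoxyphosphoryl)acetic acid (DCC, DMAP, CH2Cl2) would give the phosphonoacetate F1. NaH (THF, 0 °C to rt) would generate the phosphonate-stabilised carbanion, which opens the oxirane at C7 in the same 5-exo sense to the α-phosphono lactone F2. Paraformaldehyde added to the same flask would complete a Horner–Wadsworth–Emmons methylenation to 22, where the route is rejoined.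

2. Step 12. Oligomerisation by intermolecular metathesis at the terminal vinyl group, or failure of the hindered isopropenyl group to engage, could stop the ring closure. Fallback, setting out from 16: the order of ring formation is reversed. The annulation of step 13 on the open chain (or the phosphonate sequence of the first fallback) would give the acyclic α-methylene-γ-butyrolactone F3. Shiina esterification with 26 would give the ester F4. Ring-closing metathesis of F4 (second-generation Hoveyda–Grubbs catalyst, toluene, high dilution) would then lead to 27, which rejoins the route before step 18. In F4 the lactone turn pre-organises the two arms, no free hydroxyl remains, and the electron-poor exocyclic alkene is a poor metathesis partner.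

3. Step 6. Uncatalysed background addition to the very electrophilic enal, and conjugate addition or oligomerisation, could erode the facial selectivity and the mass balance. Fallback, setting out from 9 and 4: the lithium acetylide of 9 (n-BuLi, THF, −78 °C) would add to 4 to give the C4-epimeric alcohols F5. MnO2 would oxidise them to the ynone F6. Midland reduction with (S)-Alpine-borane (alkynyl as the small group) would return 10 as a single epimer.

**Further compounds**

F1 | step 13 | (diethoxyphosphoryl)acetate of alcohol 17 | CCOP(=O)(OCC)CC(=O)O[C@H]1/C=C(\C)CC/C=C(/C)[C@@H](O[Si](C)(C)C(C)(C)C)[C@@H]2O[C@H]12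
F2 | step 13 | α-(diethoxyphosphoryl) lactone: 22 with the exocyclic CH2 replaced by H and P(O)(OEt)2 (both epimers at that carbon) | CCOP(=O)(OCC)C1C(=O)O[C@H]2/C=C(\C)CC/C=C(/C)[C@@H](O[Si](C)(C)C(C)(C)C)[C@H](O)[C@@H]12
F3 | step 12 | (4R,5S)-4-{(1R,2R)-2-[(tert-butyldimethylsilyl)oxy]-1-hydroxy-3-methylbut-3-en-1-yl}-3-methylidene-5-[(1E)-2-methylhexa-1,5-dien-1-yl]oxolan-2-one | C=C1C(=O)O[C@@H](/C=C(\C)CCC=C)[C@H]1[C@@H](O)[C@H](O[Si](C)(C)C(C)(C)C)C(C)=C
F4 | step 12 | (2S,3S)-2,3-dimethyloxirane-2-carboxylate of F3 at its free hydroxyl | C=C1C(=O)O[C@@H](/C=C(\C)CCC=C)[C@H]1[C@@H](OC(=O)[C@@]2(C)O[C@H]2C)[C@H](O[Si](C)(C)C(C)(C)C)C(C)=C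
F5 | step 6 | ethyl (2E,7R)-7-[(tert-butyldimethylsilyl)oxy]-4-hydroxy-2,8-dimethylnona-2,8-dien-5-ynoate, both C4 epimers | CCOC(=O)/C(C)=C/C(O)C#C[C@H](O[Si](C)(C)C(C)(C)C)C(C)=C
F6 | step 6 | ethyl (2E,7R)-7-[(tert-butyldimethylsilyl)oxy]-2,8-dimethyl-4-oxonona-2,8-dien-5-ynoate | CCOC(=O)/C(C)=C/C(=O)C#C[C@H](O[Si](C)(C)C(C)(C)C)C(C)=C
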